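**Retrosynthetic overview**

- Flemistrictin D is a 2,2-dimethyl-2H-chromene (O1, C2, C3=C4, C4a, C8a) whose ring A carries C5–OH, C6–CO(CH2)2Ph, C7–OMe and C8–OH. The C8–O bond is made last, by para-hydroxylation of the C5 phenol (Elbs); the C6–C(=O) bond comes before it, by ortho-lithiation between C5–OMOM and C7–OMe and acylation with a Weinreb amide.
- The key disconnection cuts C3–C4 and O1–C2 of the pyran ring, the only ring that is built (ring A is bought). It leads back to 2,6-dihydroxy-4-methoxybenzaldehyde and 2-methylprop-1-enylboronic acid, joined by borono-Mannich alkenylation, loss of the amine and oxa-6π closure.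
- The strategy rests on this feature: C4 is the former formyl carbon on C4a, and C4a is flanked by the two oxygen-bearing carbons C5 and C8a. In the aldehyde these two hydroxyls are mirror images of each other (mirror plane through C4a and C7–OMe), so either one closes to the same chromene and the other is left as C5–OH.
- The aldehyde comes from 2,4,6-trihydroxybenzaldehyde by methylation of the 4-hydroxyl.

Key step: step 2

Remark on the chemistry: the target has no stereocenter, and its only double bond with a geometry (C3=C4) is fixed as cis by the six-membered ring. The final 5,8-hydroquinone is assumed to be isolable when handled under inert gas.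

**Route**

Step 1
Reactants: 1 2,4,6-trihydroxybenzaldehyde
Product: 2 2,6-dihydroxy-4-methoxybenzaldehyde
Conditions: Me2SO4 (1.0 equiv), K2CO3 (1.0 equiv), acetone, rt
Reagents that add atoms: dimethyl sulfate, COS(=O)(=O)OC
Why: Williamson-type O-methylation under weak-base control, in which the 4-hydroxyl, the most acidic one and the only one not hydrogen-bonded to the formyl group, should be methylated first by one equivalent of dimethyl sulfate.

Step 2
Reactants: 2 2,6-dihydroxy-4-methoxybenzaldehyde; 3 2-methylprop-1-enylboronic acid
Product: 6 7-methoxy-2,2-dimethyl-2H-chromen-5-ol, via Petasis aminophenol 4 (not isolated), via ortho-quinone methide 5 (not isolated)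
Conditions: 3 (1.5 equiv), Bn2NH (0.4 equiv), dioxane, 90 °C
Reagents that add atoms: none
Why: Dibenzylamine and the formyl group of 2 condense to an iminium ion, the adjacent phenoxide binds boronic acid 3 as a tetracoordinate boronate, and the 2-methylprop-1-enyl group migrates from boron to the iminium carbon within this complex, forming C3–C4 and giving aminophenol 4 (Petasis borono-Mannich reaction; the Bn2N group of 4 is that of the amine catalyst). At 90 °C the benzylic C–N bond of 4, weakened by the para-methoxy and the two ortho-oxygen substituents, ionises with return of dibenzylamine to the cycle and gives ortho-quinone methide 5. The 1-oxatriene O=C–C=C–C=C of 5 then closes thermally by a disrotatory oxa-6π electrocyclisation in which the carbonyl oxygen bonds to the dimethyl-substituted terminus, which forms O1–C2, closes the six-membered pyran ring and restores the aromaticity of ring A. The closest known reaction type is the amine-promoted condensation of salicylaldehydes with alkenylboronic acids to 2H-chromenes. No stereocenter remains, since C2 carries two methyl groups and the stereocenter of 4 is lost in 5. The only selectivity needed is the choice of the hydroxyl that becomes O1, and the substrate removes it: the formyl carbon lies on the mirror plane of 2, both hydroxyls are identical, either alkene geometry of 5 can close after a proton shift between the two oxygens, and the hydroxyl left over is C5–OH.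

Step 3
Reactants: 6 7-methoxy-2,2-dimethyl-2H-chromen-5-ol
Product: 7 7-methoxy-5-(methoxymethoxy)-2,2-dimethyl-2H-chromene
Conditions: MOMCl, iPr2NEt, CH2Cl2, 0 °C → rt
Reagents that add atoms: chloromethyl methyl ether, COCCl
Why: MOM ether formation (O-alkylation of a free, non-chelated phenol), which masks the acidic hydroxyl for step 5 and installs the strongest ortho-directing group of ring A at C5.

Step 4
Reactants: 8 3-phenylpropanoic acid
Product: 10 N-methoxy-N-methyl-3-phenylpropanamide, via acyl imidazolide 9 (not isolated)
Conditions: CDI, CH2Cl2, rt; then MeNHOMe·HCl, rt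
Reagents that add atoms: N,O-dimethylhydroxylamine hydrochloride, CNOC.Cl
Why: Weinreb amide formation by CDI activation, in which the acid gives acyl imidazolide 9 with loss of CO2 and 9 acylates the hydroxylamine set free from its hydrochloride by the imidazole formed in the activation.

Step 5
Reactants: 7 7-methoxy-5-(methoxymethoxy)-2,2-dimethyl-2H-chromene; 10 N-methoxy-N-methyl-3-phenylpropanamide
Product: 13 1-[7-methoxy-5-(methoxymethoxy)-2,2-dimethyl-2H-chromen-6-yl]-3-phenylpropan-1-one, via C6 aryllithium 11 (not isolated), via tetrahedral lithium adduct 12 (not isolated)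
Conditions: n-BuLi (1.1 equiv), TMEDA, THF, 0 °C; then 10, −78 °C → rt; aq. NH4Cl
Reagents that add atoms: none
Why: Directed ortho-metalation followed by Weinreb ketone synthesis, in which C6–H, lying between the chelating OMOM group and the methoxy group, should be removed in preference to C8–H, which has only the methoxy group and the pyran oxygen as neighbours, and the chelated adduct 12 stops a second addition and gives the ketone only on work-up.

Step 6
Reactants: 13 1-[7-methoxy-5-(methoxymethoxy)-2,2-dimethyl-2H-chromen-6-yl]-3-phenylpropan-1-one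
Product: 14 1-(5-hydroxy-7-methoxy-2,2-dimethyl-2H-chromen-6-yl)-3-phenylpropan-1-one
Conditions: 3 M HCl, MeOH, 50 °C
Reagents that add atoms: none
Why: Acid-catalysed acetal cleavage (MOM removal by transacetalisation to methanol), which is fast for a MOM ether ortho to a ketone because the freed phenol is held in a hydrogen bond to the carbonyl, while the acyl-deactivated chromene should tolerate dilute acid.

Step 7
Reactants: 14 1-(5-hydroxy-7-methoxy-2,2-dimethyl-2H-chromen-6-yl)-3-phenylpropan-1-one
Product: 16 Flemistrictin D [1-(5,8-dihydroxy-7-methoxy-2,2-dimethyl-2H-chromen-6-yl)-3-phenylpropan-1-one], via aryl sulfate potassium salt 15 (not isolated)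
Conditions: K2S2O8 (1.1 equiv), 10% aq. KOH, pyridine, 0 °C → rt; then HCl to pH 1, 60 °C, N2
Reagents that add atoms: potassium peroxodisulfate, [K+].[K+].[O-]S(=O)(=O)OOS(=O)(=O)[O-]
Why: Elbs persulfate oxidation, in which the phenoxide of 14 attacks the peroxide oxygen through its para carbon C8 (the only free position of ring A) to give sulfate 15, which resists further oxidation in the alkaline medium and releases the C8 hydroxyl on acid hydrolysis, a reaction type known for chelated 5-hydroxy-7-alkoxy benzopyranones.

**Compound list**

1 | 2,4,6-trihydroxybenzaldehyde | O=Cc1c(O)cc(O)cc1O | starting material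
2 | 2,6-dihydroxy-4-methoxybenzaldehyde | COc1cc(O)c(C=O)c(O)c1 | intermediate
3 | 2-methylprop-1-enylboronic acid | CC(C)=CB(O)O | starting material
4 | 2-[1-(dibenzylamino)-3-methylbut-2-en-1-yl]-5-methoxybenzene-1,3-diol (racemic, not isolated) | COc1cc(O)c(C(C=C(C)C)N(Cc2ccccc2)Cc2ccccc2)c(O)c1 | intermediate
5 | 5-hydroxy-3-methoxy-6-(3-methylbut-2-en-1-ylidene)cyclohexa-2,4-dien-1-one (not isolated) | COC1=CC(=O)C(=CC=C(C)C)C(O)=C1 | intermediate
6 | 7-methoxy-2,2-dimethyl-2H-chromen-5-ol | COc1cc(O)c2C=CC(C)(C)Oc2c1 | intermediate
7 | 7-methoxy-5-(methoxymethoxy)-2,2-dimethyl-2H-chromene | COCOc1cc(OC)cc2OC(C)(C)C=Cc12 | intermediate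
8 | 3-phenylpropanoic acid | OC(=O)CCc1ccccc1 | starting material
9 | 1-(1H-imidazol-1-yl)-3-phenylpropan-1-one (not isolated) | O=C(CCc1ccccc1)n1ccnc1 | intermediate
10 | N-methoxy-N-methyl-3-phenylpropanamide | CON(C)C(=O)CCc1ccccc1 | intermediate
11 | [7-methoxy-5-(methoxymethoxy)-2,2-dimethyl-2H-chromen-6-yl]lithium (not isolated) | COc1cc2OC(C)(C)C=Cc2c(OCOC)c1[Li] | intermediate
12 | lithium 1-[7-methoxy-5-(methoxymethoxy)-2,2-dimethyl-2H-chromen-6-yl]-1-[methoxy(methyl)amino]-3-phenylpropan-1-olate (racemic, not isolated) | COc1cc2OC(C)(C)C=Cc2c(OCOC)c1C(O[Li])(CCc1ccccc1)N(C)OC | intermediate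
13 | 1-[7-methoxy-5-(methoxymethoxy)-2,2-dimethyl-2H-chromen-6-yl]-3-phenylpropan-1-one | COc1cc2OC(C)(C)C=Cc2c(OCOC)c1C(=O)CCc1ccccc1 | intermediate
14 | 1-(5-hydroxy-7-methoxy-2,2-dimethyl-2H-chromen-6-yl)-3-phenylpropan-1-one | COc1cc2OC(C)(C)C=Cc2c(O)c1C(=O)CCc1ccccc1 | intermediate
15 | potassium 5-hydroxy-7-methoxy-2,2-dimethyl-6-(3-phenylpropanoyl)-2H-chromen-8-yl sulfate (not isolated) | COc1c(OS(=O)(=O)[O-])c2OC(C)(C)C=Cc2c(O)c1C(=O)CCc1ccccc1.[K+] | intermediate
16 | Flemistrictin D, 1-(5,8-dihydroxy-7-methoxy-2,2-dimethyl-2H-chromen-6-yl)-3-phenylpropan-1-one | COc1c(O)c2c(c(O)c1C(=O)CCc1ccccc1)C=CC(C)(C)O2 | target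

**Step count**

Total: 7 steps. Longest linear sequence: 6 steps (steps 1, 2, 3, 5, 6, 7 from 2,4,6-trihydroxybenzaldehyde); step 4 is a one-step side branch.

**Steps most likely to fail, with fallbacks**

Step 7 (Elbs hydroxylation). Persulfate hydroxylations often stop at partial conversion. Persulfate may also attack the C3=C4 double bond, the chromene may be hydrated or dimerised by acid while the sulfate ester is hydrolysed, and the hydroquinone may be oxidised by air during isolation. The fallback brings in the C8 oxygen before the acyl group and sets out from chromenol 6. Teuber oxidation of the free, non-chelated phenol with (KSO3)2NO (Fremy's salt) in KH2PO4-buffered aqueous acetone should give 7-methoxy-2,2-dimethyl-2H-chromene-5,8-dione F1. Reduction with Na2S2O4 gives 7-methoxy-2,2-dimethyl-2H-chromene-5,8-diol F2, which is protected at once with MOMCl and iPr2NEt as 7-methoxy-5,8-bis(methoxymethoxy)-2,2-dimethyl-2H-chromene F3. Its only aromatic hydrogen is at C6, between an OMOM and the OMe group, so lithiation with n-BuLi can only give [7-methoxy-5,8-bis(methoxymethoxy)-2,2-dimethyl-2H-chromen-6-yl]lithium F4. With Weinreb amide 10 this gives lithium 1-[7-methoxy-5,8-bis(methoxymethoxy)-2,2-dimethyl-2H-chromen-6-yl]-1-[methoxy(methyl)amino]-3-phenylpropan-1-olate F5, and work-up gives 1-[7-methoxy-5,8-bis(methoxymethoxy)-2,2-dimethyl-2H-chromen-6-yl]-3-phenylpropan-1-one F6. HCl in methanol removes both MOM groups and the sequence comes back to the route at target 16, in place of steps 3, 5, 6 and 7.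

Step 2 (key step). The β,β-disubstituted alkenyl group may transfer slowly to an iminium ion that is made poorly electrophilic by three oxygen donors. Boronic acid 3 may be protodeboronated at 90 °C, and quinone methide 5 may be captured by the nucleophilic product before it closes, which leads to oligomers. The fallback keeps the symmetric aldehyde and the same two bonds but forms them by carbonyl chemistry, setting out from aldehyde 2. Wittig olefination with Ph3P=CHCO2Et in refluxing N,N-diethylaniline gives ethyl (E)-3-(2,6-dihydroxy-4-methoxyphenyl)prop-2-enoate F7. In the same flask this isomerises and lactonises to 5-hydroxy-7-methoxy-2H-chromen-2-one F8; either hydroxyl gives the same coumarin. Excess MeLi (THF, 0 °C) adds twice to the lactone carbonyl and gives 2-[(Z)-3-hydroxy-3-methylbut-1-en-1-yl]-5-methoxybenzene-1,3-diol F9. Brief treatment with PPTS in toluene ionises the tertiary allylic alcohol and closes the pyran ring by cyclodehydration, coming back to the route at chromenol 6.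

Step 5 (lithiation and acylation). Metalation at C8 may compete with metalation at C6, and the hindered aryllithium may take a proton from the α-CH2 of amide 10 instead of adding to it. The fallback uses an ortho-specific formylation of the free phenol and sets out from chromenol 6. Casnati–Skattebøl formylation (MgCl2, Et3N, paraformaldehyde, MeCN, reflux) delivers formaldehyde through the magnesium phenoxide and can reach only C6, since the other ortho position is C4a. It should give 5-hydroxy-7-methoxy-2,2-dimethyl-2H-chromene-6-carbaldehyde F10. Addition of 2-phenylethylmagnesium bromide (2.5 equiv, THF, 0 °C) gives racemic 1-(5-hydroxy-7-methoxy-2,2-dimethyl-2H-chromen-6-yl)-3-phenylpropan-1-ol F11, which is oxidised without storage by MnO2 in CH2Cl2. The sequence comes back to the route at ketone 14, so that steps 3 to 6 are not needed.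

**Further compounds**

F1 | step 7 | 7-methoxy-2,2-dimethyl-2H-chromene-5,8-dione | COC1=CC(=O)C2=C(OC(C)(C)C=C2)C1=O
F2 | step 7 | 7-methoxy-2,2-dimethyl-2H-chromene-5,8-diol | COc1cc(O)c2C=CC(C)(C)Oc2c1O
F3 | step 7 | 7-methoxy-5,8-bis(methoxymethoxy)-2,2-dimethyl-2H-chromene | COCOc1cc(OC)c(OCOC)c2OC(C)(C)C=Cc12
F4 | step 7 | [7-methoxy-5,8-bis(methoxymethoxy)-2,2-dimethyl-2H-chromen-6-yl]lithium | COCOc1c([Li])c(OC)c(OCOC)c2OC(C)(C)C=Cc12
F5 | step 7 | lithium 1-[7-methoxy-5,8-bis(methoxymethoxy)-2,2-dimethyl-2H-chromen-6-yl]-1-[methoxy(methyl)amino]-3-phenylpropan-1-olate | COCOc1c(C(O[Li])(CCc3ccccc3)N(C)OC)c(OC)c(OCOC)c2OC(C)(C)C=Cc12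
F6 | step 7 | 1-[7-methoxy-5,8-bis(methoxymethoxy)-2,2-dimethyl-2H-chromen-6-yl]-3-phenylpropan-1-one | COCOc1c(C(=O)CCc3ccccc3)c(OC)c(OCOC)c2OC(C)(C)C=Cc12
F7 | step 2 | ethyl (E)-3-(2,6-dihydroxy-4-methoxyphenyl)prop-2-enoate | CCOC(=O)/C=C/c1c(O)cc(OC)cc1O
F8 | step 2 | 5-hydroxy-7-methoxy-2H-chromen-2-one | COc1cc(O)c2C=CC(=O)Oc2c1
F9 | step 2 | 2-[(Z)-3-hydroxy-3-methylbut-1-en-1-yl]-5-methoxybenzene-1,3-diol | COc1cc(O)c(/C=C\C(C)(C)O)c(O)c1
F10 | step 5 | 5-hydroxy-7-methoxy-2,2-dimethyl-2H-chromene-6-carbaldehyde | COc1cc2OC(C)(C)C=Cc2c(O)c1C=O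
F11 | step 5 | 1-(5-hydroxy-7-methoxy-2,2-dimethyl-2H-chromen-6-yl)-3-phenylpropan-1-ol (racemic) | COc1cc2OC(C)(C)C=Cc2c(O)c1C(O)CCc1ccccc1
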